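Complex with one exchanged appears with one leaving ligand freed and one incoming ligand spent, while the scavenger removes leaving ligand, so the flask can be followed by counting turnovers T per starting complex.

the same everywhere: starting complex 0.10 M
- north: incoming ligand 1.1 equiv; leaving ligand 2 equiv; scavenger 2.2 equiv; run made earlier
- south-west: incoming ligand 1.1 equiv; leaving ligand 2 equiv; scavenger 2.3 equiv; run made earlier
- maple: incoming ligand 1.10 equiv; leaving ligand 2.00 equiv; scavenger 2.00 equiv; time 15 min
- elm: incoming ligand 1.10 equiv; leaving ligand 2.00 equiv; scavenger 1.50 equiv; time 15 min

| run | time / min | starting complex / % | complex with one exchanged / % |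
|---|---|---|---|
| north | 0.833 | 89.7 | 9.5 |
| north | 1.33 | 83.9 | 14.6 |
| north | 2.00 | 76.9 | 21.9 |
| north | 3.00 | 68.5 | 28.5 |
| north | 5.00 | 56.7 | 38.0 |
| north | 6.00 | 52.9 | 40.7 |
| north | 10.0 | 45.1 | 45.7 |
| south-west | 0.500 | 94.1 | 5.7 |
| south-west | 1.50 | 81.8 | 16.8 |
| south-west | 3.00 | 68.4 | 29.7 |
| south-west | 5.00 | 56.1 | 38.3 |
| south-west | 6.00 | 54.2 | 41.2 |
| south-west | 8.00 | 46.4 | 45.2 |
| south-west | 10.0 | 44.3 | 46.5 |

(readings scatter by 0.5 percentage points)

1. part of the starting complex that has reacted at the end, maple
2. part of the starting complex that has reacted at the end, elm
3. what raising the equivalents of scavenger from its lowest to its highest value here does to the part of the starting complex that has reacted (changes below 5 percentage points count as none) (it rises / no change / it falls)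

- a reading or a percentage of leaving ligand counts all its forms, free or not

The first north reading gives a pseudo-first-order start, k = 0.130 /min. The rate then slows by factors in T. Starting complex scales it by 1 − T, and incoming ligand, charged at x equivalents, by 1 − T/x. The way back grows as T(u + T), where u is leaving ligand charged minus scavenger charged, 0.500 equiv in elm. The last north reading, counting the missing percentage twice, stands at 0.641 equiv of turnover, and there the quotient of products over reactants reads 0.974.

My own reckoning takes that quotient as 1, lets the scavenger act at once and neglects the second exchange. The squared terms then cancel, the net rate falls in a straight line with T, and it reaches zero at the standstill count T* = x/(1 + x + u), which is 42.3% for elm and 52.4% for maple. At T* in elm, the factors 57.7% and 61.5% leave the forward rate at 35.5% of its start, and the way back cancels that remainder. The straight-line fall has time constant T*/k, 3.24 min in elm, so after 15 min a share 0.976% of the way remains in elm and 2.38% in maple. The reckoned rise of 10 percentage points exceeds the margin.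

The forecast says 57% for maple, 49% for elm and it rises, with exchange “held back by free leaving ligand once the scavenger is used up”. Both its numbers stand above mine.

The flask gives 53.8% in maple and 45.2% in elm, a change of 8.6 points: it rises. Elm stands at 45.1% after ten times the time. T* lies 2.9 points below elm and 1.4 points below maple.

    starting complex + incoming ligand ⇌ leaving ligand + complex with one exchanged (K = 1.60, k = 0.0290 /M/s)
    complex with one exchanged + incoming ligand ⇌ leaving ligand + complex with two exchanged (K = 2.40, k = 0.00960 /M/s)
    leaving ligand + incoming ligand ⇌ idle adduct, settled at all times (K = 6.10 /M)
    scavenger + leaving ligand → scavenged by-product (k = 0.370 /M/s)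
    incoming ligand → decomposition product (k = 6.10 × 10⁻⁷ /s)

In the neighbour of elm charged at 0.040 M of starting complex, T* holds equivalents and no concentration, so it stays 42.3%. The computed answer there is 41.0%.

The readings are simulated from invented constants; scatter was added.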